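**Remark on the chemistry.** Rings are lettered A to F along the chain, starting at the 2,4,6-trihydroxyphenyl end. In rings B to F, C1 is the carbon bonded to the ether oxygen on the ring A side. Oligomers are written from the ring F end (F–E, F–E–D and so on). Every oxan-2-yl (tetrahydropyranyl) ether is used as the racemate. The three phenols 1, 6 and 12 are taken to be commercial.

## Structural features

The target is a linear hexamer of six benzene rings joined only by five diaryl ether oxygens; it has sixteen free phenolic hydroxyls, no stereocentre and no ring fusion. Ring A is a 2,4,6-trihydroxyphenyl group bound through C1. Rings B and D are para-linked (oxygen at C1 and C4, hydroxyl at C3 and C5). Rings C and E are ortho-linked (oxygen at C1 and C2, hydroxyl at C3, C4, C5). Ring F is a 3,4,5-trihydroxyphenoxy group. The pyrogallol- and phloroglucinol-type rings are easily oxidised in air, above all as phenoxides, so the free polyphenol should appear only at the very end. The real difficulty is the five ether bonds: C1 of ring A and C4 of rings B and D lie between two oxygenated carbons, and C2 of rings C and E lies between an ether carbon and a hydroxyl carbon. These carbons are electron-rich and crowded, which rules out direct nucleophilic substitution and makes copper couplings unattractive. The key step exploits the fact that each of these ether carbons has hydroxyl-bearing carbons ortho or para to it: C2 and C6 of ring A, and C3 and C5 of rings B, C, D and E. If these ten carbons carry formyl groups, each ether carbon is activated for fluoride displacement, and the formyl groups can afterwards be turned into the hydroxyls. A ring-by-ring check of the decaaldehyde and of its decahydroxy product against the target shows every formyl on a carbon that is hydroxylated in the target, with the six methoxy groups accounting for the other six hydroxyls; no structure needs correction.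

## Logic of the disconnections

**24 ⇒ 23.** The six O–CH3 bonds are cut last (O4 of rings A, C and E, and O3, O4, O5 of ring F). These oxygens sit on carbons that never carry an activating group, so they are carried from the starting materials as methyl ethers, which are inert to organolithium, carbonate, dilute acid and peroxide. This leaves a single deprotection at the end. The forward step must cleave six aryl methyl ethers without touching five diaryl ethers, on a substrate that already has ten free hydroxyls.

**23 ⇒ 21 (through 22).** Ten aryl C–O bonds are cut and replaced by ten aryl C–CHO bonds. This turns an electron-rich polyphenol, whose ether carbons cannot be made by substitution, into an electron-poor decaaldehyde in which every ether carbon is ortho or para to formyl. Ten hydroxyls then need no protecting group at any stage. The demand on the forward step is aryl migration in preference to hydride migration, ten times in one molecule.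

**21 ⇒ 20 + 11.** The bond from the ring B oxygen to C1 of ring A is cut. C1 of ring A lies between two formyl groups, so fluoride there is a good leaving group, and 11 is a small symmetrical monomer. The phenoxide of 20 must attack the C–F carbon of 11 faster than any aryloxy-bearing carbon flanked by formyl groups in 20 or 21.

**20 ⇒ 19 ⇒ 18 + 10; 18 ⇒ 17 ⇒ 16 + 5; 16 ⇒ 15 ⇒ 14 + 10; 14 ⇒ 13 ⇒ 12 + 5.** Each cycle cuts one ether bond (O–C4 of ring B or D, O–C2 of ring C or E) and the acetal C–O bond of a phenol mask. Growth from ring F towards ring A keeps the chain as the nucleophile and the incoming two-formyl monomer as the electrophile. The chain never holds a fluoride and the monomer never a free phenol, so oligomerisation is excluded. The chain phenol is always meta to its own formyl groups and therefore stays nucleophilic. Only two monomers are needed, each used twice. The mask must survive carbonate and fluoride and come off without base or reductant, which is why an acetal is chosen; in each coupling, fluoride displacement must outrun exchange of existing ether bonds.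

**10 and 11 ⇒ 9 ⇒ 8 ⇒ 7 ⇒ 6.** The acetal or methyl C–O bond is cut first, then the two formyl groups are traced back to methyl groups through benzylic C–Br bonds. In 6 the fluorine, the oxygen and both carbons are already in the right places, and the single intermediate 9 serves rings A, B and D. Bromination must go to the methyl groups and not the ring, hence the acetate, and hydrolysis must be acidic so that the newly activated fluoride is not displaced.

**5 ⇒ 3 ⇒ 2 ⇒ 1.** Two aryl C–CHO bonds, a C–Br bond and the acetal are cut. In 1 the fluorine, methoxy and hydroxyl are correctly placed. C3 is the most acidic ring position (between F and OMe) and C5 the most electron-rich (ortho to OMe, para to F). One formyl therefore enters by deprotonation and the other through a bromide. The bromination must be regioselective, and the first aldehyde must stay masked in the flask (as 4) while the second is introduced.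

## Other disconnections considered

**Alternative 1:** The cut removes three C–C bonds of ring D (C1–C6, C2–C3 and C3–C4). This divides the molecule into the 4-aryloxy-3-ethoxycyclobutenone A2 (rings E and F) and the aryl ethynyl ether A3 (rings A, B and C). In the forward step, heating opens A2 to a vinylketene, which adds the alkyne of A3; ring opening of the new cyclobutenone and 6π closure would give A1, with ring D formed as a phenol.
- In its favour: it is convergent and joins two halves of similar size. The crowded C4–O bond of ring D is made as an alkyl aryl ether before ring D exists. Regiochemistry follows from the polarity of the ynol ether. Ring D would emerge with its three oxygens differentiated.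
- Against it here: aryl ethynyl ethers are weaker ketenophiles than alkyl ynol ethers and tend to polymerise or hydrate at the temperatures needed. A2 and A3 each need their own multistep synthesis. The three other ether bonds (A–B and B–C in A3, E–F in A2) must still be made between unactivated, flanked, oxygenated carbons, which is the problem the chosen plan removes. A1 carries fifteen alkyl ethers to cleave, against six in 23.
- Comparison: on structure it solves two of the five ether bonds, where the chosen plan solves all five with one reaction type. On mechanism it is the better of the two in precedent, because benzannulation with heteroatom-substituted alkynes is an established class and the tenfold oxidation is not. On step economy its longest linear sequence would be shorter, which is a point in its favour, but its total step count is unlikely to be lower.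

**Alternative 2:** The cut removes the two C–O bonds at C1 and C2 of ring E, so that ring E comes from pyrogallol A5. In the forward step, A5 is oxidised at a carbon anode to the hydroxy-ortho-quinone A7, the hindered phenol A6 (ring D) adds through oxygen at C5 to give the triol A8, and a second oxidation and addition of 12 at the adjacent carbon would give A4.
- In its favour: ring E comes from the cheapest possible triol without protecting groups, the oxidant is the electrode, and two ether bonds form in one operation. For the D–E–F portion this is better in step and atom economy and gentler in reagents than the chosen plan.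
- Against it here: phenols are ambident, and 12 has two free, strongly nucleophilic ring carbons ortho to its hydroxyl, so C–C bond formation is to be expected. A6, 12, A8 and A4 are oxidised at potentials close to that of A5, which invites homo-coupling and over-oxidation. A7 condenses with itself to benzotropolone-type products. The regiochemistry of the second addition rests on a small electronic bias. Only two of the five ether bonds are addressed, and ring D of A4 must afterwards be joined through O1 to the unactivated, flanked C2 of ring C.
- Comparison: on structure it covers two ether bonds against five. On mechanism the chosen plan is the better one, since the site of each bond is fixed by the position of a fluorine atom and not by relative oxidation potentials. On step economy the alternative is the better one locally and probably the worse one overall.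

**Alternative 3:** The cut removes the C2–C3 bond of ring A, so that ring A is folded from the 2-aryloxy-3,5-dioxohexanoate A10, which already carries rings B to F. In the forward step, Mg(OMe)2 brings the terminal methyl carbon of A10 onto the ester carbonyl, and the resulting cyclohexanetrione enolises to the triol A9.
- In its favour: it follows the polyketide origin of phloroglucinols. The most crowded ether carbon, C1 of ring A, is made as an sp3 carbon by simple O-alkylation. Ring A arrives as a free triol with no protecting group. For ring A this is equal to or better than the chosen plan.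
- Against it here: it builds only the terminal ring and one ether bond; the pentaaryl tetraether part of A10 with thirteen methyl ethers must come from another method for four hindered ethers. 3,5-Dioxo esters also close through oxygen to 4-hydroxy-2-pyranones or by aldol modes to resorcylates, so C-acylation needs close control. Thirteen methyl ethers remain to be cleaved, against six.
- Comparison: on structure it solves one of five ether bonds. On mechanism the cyclisation is a known reaction type, which is a point in its favour against the unprecedented tenfold oxidation. On step economy it saves steps only for ring A.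

Key step: step 18

## Route

**Step 1**
Reactants: 1 2-fluoro-4-methoxyphenol
Product: 2 2-(2-fluoro-4-methoxyphenoxy)oxane (racemic)
Conditions: 3,4-dihydro-2H-pyran, PPTS (cat.), CH2Cl2, rt
Reagents that add atoms: 3,4-dihydro-2H-pyran, C1=COCCC1
Why: Acid-catalysed addition of the phenol to the enol ether (tetrahydropyranylation); the acetal tolerates organolithium and carbonate and is later removed by dilute acid that leaves aldehydes alone.

**Step 2**
Reactants: 2 2-(2-fluoro-4-methoxyphenoxy)oxane
Product: 3 2-(5-bromo-2-fluoro-4-methoxyphenoxy)oxane (racemic)
Conditions: NBS, DMF, 0 °C → rt, dark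
Reagents that add atoms: N-bromosuccinimide, O=C1CCC(=O)N1Br
Why: Electrophilic aromatic bromination; C5 is ortho to methoxy and para to fluorine, C6 is meta to both, and C3 is shielded between F and OMe. DMF keeps the medium free of acid so the acetal should survive.

**Step 3**
Reactants: 3 2-(5-bromo-2-fluoro-4-methoxyphenoxy)oxane
Product: 5 4-fluoro-2-methoxy-5-(oxan-2-yloxy)benzene-1,3-dicarbaldehyde (racemic), via lithium α-amino alkoxide 4 (not isolated)
Conditions: n-BuLi, THF, −78 °C; DMF (1.0 equiv); lithium 2,2,6,6-tetramethylpiperidide (LiTMP), −78 °C; DMF; AcOH, −78 °C → rt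
Reagents that add atoms: N,N-dimethylformamide, CN(C)C=O
Why: Bromine–lithium exchange and formylation give 4, in which the first aldehyde stays masked as its tetrahedral adduct; the amide base then removes the most acidic ring proton, between F and OMe (directed ortho-metalation), and a second DMF quench adds the other formyl group. The cold acetic acid quench protonates the released dimethylamine before it can displace the now activated fluoride.

**Step 4**
Reactants: 6 4-fluoro-3,5-dimethylphenol
Product: 7 4-fluoro-3,5-dimethylphenyl acetate
Conditions: Ac2O, Et3N, DMAP (cat.), CH2Cl2, 0 °C → rt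
Reagents that add atoms: acetic anhydride, CC(=O)OC(C)=O
Why: O-Acylation; the acetate lowers the electron density of the ring so that the radical bromination that follows attacks the methyl groups and not the ring.

**Step 5**
Reactants: 7 4-fluoro-3,5-dimethylphenyl acetate
Product: 8 3,5-bis(dibromomethyl)-4-fluorophenyl acetate
Conditions: NBS (4.4 equiv), AIBN (cat.), PhCF3, 90 °C
Reagents that add atoms: N-bromosuccinimide, O=C1CCC(=O)N1Br
Why: Wohl–Ziegler benzylic bromination; each methyl group takes two bromine atoms and the third enters slowly for steric reasons, so the bis(dibromomethyl) compound is the natural end point.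

**Step 6**
Reactants: 8 3,5-bis(dibromomethyl)-4-fluorophenyl acetate
Product: 9 2-fluoro-5-hydroxybenzene-1,3-dicarbaldehyde
Conditions: 85% aq. HCO2H, 100 °C
Reagents that add atoms: water, O
Why: Solvolysis of the two benzal bromides to aldehydes; the HBr set free catalyses hydrolysis of the aryl acetate in the same pot. The acidic medium keeps the phenol protonated, so the fluoride, now activated by two ortho formyl groups, is not attacked.

**Step 7**
Reactants: 9 2-fluoro-5-hydroxybenzene-1,3-dicarbaldehyde
Product: 10 2-fluoro-5-(oxan-2-yloxy)benzene-1,3-dicarbaldehyde (racemic)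
Conditions: 3,4-dihydro-2H-pyran, PPTS (cat.), CH2Cl2/THF, rt
Reagents that add atoms: 3,4-dihydro-2H-pyran, C1=COCCC1
Why: Tetrahydropyranylation under acid catalysis; no phenoxide is formed, so the monomer cannot condense with itself through its activated fluoride.

**Step 8**
Reactants: 9 2-fluoro-5-hydroxybenzene-1,3-dicarbaldehyde
Product: 11 2-fluoro-5-methoxybenzene-1,3-dicarbaldehyde
Conditions: MeI (excess), K2CO3, acetone, rt
Reagents that add atoms: iodomethane, CI
Why: Williamson O-methylation; with excess iodomethane at room temperature the phenoxide, which is weakly nucleophilic because of its two formyl groups, should be methylated much faster than it attacks a fluoroarene.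

**Step 9**
Reactants: 12 3,4,5-trimethoxyphenol; 5 4-fluoro-2-methoxy-5-(oxan-2-yloxy)benzene-1,3-dicarbaldehyde
Product: 13 2-methoxy-5-(oxan-2-yloxy)-4-(3,4,5-trimethoxyphenoxy)benzene-1,3-dicarbaldehyde (F–E dialdehyde, ring E O1 as oxan-2-yl ether; racemic)
Conditions: K2CO3, DMF, rt
Reagents that add atoms: none
Why: Nucleophilic aromatic substitution by addition–elimination; the fluorinated carbon is ortho to one formyl group and para to the other, which stabilise the Meisenheimer adduct. The methoxy group between the two formyl groups is a far poorer leaving group and the acetal is inert to carbonate.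

**Step 10**
Reactants: 13 F–E dialdehyde oxan-2-yl ether
Product: 14 5-hydroxy-2-methoxy-4-(3,4,5-trimethoxyphenoxy)benzene-1,3-dicarbaldehyde (F–E phenol)
Conditions: p-TsOH·H2O (cat.), THF/H2O, 40 °C
Reagents that add atoms: none
Why: Acid hydrolysis of the aryl acetal; aldehydes, methyl ethers and the diaryl ether are stable, and water as co-solvent prevents acetal formation at the formyl groups.

**Step 11**
Reactants: 14 F–E phenol; 10 2-fluoro-5-(oxan-2-yloxy)benzene-1,3-dicarbaldehyde
Product: 15 2-[3,5-diformyl-4-methoxy-2-(3,4,5-trimethoxyphenoxy)phenoxy]-5-(oxan-2-yloxy)benzene-1,3-dicarbaldehyde (F–E–D tetraaldehyde, ring D O1 as oxan-2-yl ether; racemic)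
Conditions: K2CO3, DMF, rt
Reagents that add atoms: none
Why: Nucleophilic aromatic substitution; the fluoride of 10 lies between two formyl groups, and the phenoxide of 14 is meta to its own formyl groups and therefore remains nucleophilic.

**Step 12**
Reactants: 15 F–E–D tetraaldehyde oxan-2-yl ether
Product: 16 2-[3,5-diformyl-4-methoxy-2-(3,4,5-trimethoxyphenoxy)phenoxy]-5-hydroxybenzene-1,3-dicarbaldehyde (F–E–D phenol)
Conditions: p-TsOH·H2O (cat.), THF/H2O, 40 °C
Reagents that add atoms: none
Why: Acid hydrolysis of the acetal as in step 10.

**Step 13**
Reactants: 16 F–E–D phenol; 5 4-fluoro-2-methoxy-5-(oxan-2-yloxy)benzene-1,3-dicarbaldehyde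
Product: 17 F–E–D–C hexaaldehyde, ring C O1 as oxan-2-yl ether (ring C: formyl at C3 and C5, methoxy at C4, C2 bonded to the ring D oxygen; racemic)
Conditions: K2CO3, DMF, rt
Reagents that add atoms: none
Why: Nucleophilic aromatic substitution at the ortho- and para-activated fluoride of 5; the phenoxide of 16 has no ortho substituent and is para to the ether carbon of ring D, which its donation also shields from exchange.

**Step 14**
Reactants: 17 F–E–D–C hexaaldehyde oxan-2-yl ether
Product: 18 F–E–D–C hexaaldehyde with free hydroxyl at C1 of ring C
Conditions: p-TsOH·H2O (cat.), THF/H2O, 40 °C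
Reagents that add atoms: none
Why: Acid hydrolysis of the acetal as in step 10.

**Step 15**
Reactants: 18 F–E–D–C phenol; 10 2-fluoro-5-(oxan-2-yloxy)benzene-1,3-dicarbaldehyde
Product: 19 F–E–D–C–B octaaldehyde, ring B O1 as oxan-2-yl ether (ring B: formyl at C3 and C5, C4 bonded to the ring C oxygen; racemic)
Conditions: K2CO3, DMF, rt
Reagents that add atoms: none
Why: Nucleophilic aromatic substitution as in step 11; fluoride is displaced much faster than the aryloxy groups on the formyl-flanked ether carbons already present, so a short reaction at room temperature should leave those untouched.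

**Step 16**
Reactants: 19 F–E–D–C–B octaaldehyde oxan-2-yl ether
Product: 20 F–E–D–C–B octaaldehyde with free hydroxyl at C1 of ring B
Conditions: p-TsOH·H2O (cat.), THF/H2O, 40 °C
Reagents that add atoms: none
Why: Acid hydrolysis of the acetal as in step 10.

**Step 17**
Reactants: 20 F–E–D–C–B phenol; 11 2-fluoro-5-methoxybenzene-1,3-dicarbaldehyde
Product: 21 hexaaryl pentaether decacarbaldehyde (formyl at C2 and C6 of ring A and at C3 and C5 of rings B, C, D and E; methoxy at C4 of rings A, C and E and at C3, C4, C5 of ring F)
Conditions: K2CO3, DMF, rt
Reagents that add atoms: none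
Why: Nucleophilic aromatic substitution at the doubly ortho-activated fluoride of 11 by an unhindered phenoxide; this closes the chain with no group left to unmask.

**Step 18**
Reactants: 21 hexaaryl pentaether decacarbaldehyde
Product: 23 decahydroxy hexaaryl pentaether hexamethyl ether (hydroxyl at every former formyl carbon), via decaformate 22 (not isolated)
Conditions: 30% aq. H2O2 (excess), (PhSe)2 (cat.), CH2Cl2, rt; aq. Na2SO3 wash; K2CO3 (cat.), MeOH, Ar, 0 °C; 1 M HCl
Reagents that add atoms: hydrogen peroxide, OO
Why: Proposed new method: (PhSe)2 is oxidised by H2O2 to benzeneperoxyseleninic acid, which adds to each formyl carbon to give a Criegee-type peroxy hemiacetal; a 1,2-shift of the aryl carbon from carbon to oxygen with loss of benzeneseleninate gives an aryl formate, and methanolysis then frees the phenol, so that ten aryl C–O bonds take the place of ten aryl C–CHO bonds. The closest known reaction type is the Dakin or Baeyer–Villiger oxidation of alkoxy- and aryloxybenzaldehydes to phenols with peracids or with H2O2 and a diselenide, established for molecules with one or two formyl groups; new here are the tenfold use in one substrate and rings that begin with two formyl groups each. No ring is closed and no stereocentre is formed. The selectivity needed is aryl over hydride migration at every site, and the substrate secures it through oxygen lone pairs: each formyl carbon of rings A, B and D is ortho to an aryloxy oxygen, and each formyl carbon of rings C and E is ortho to methoxy and ortho or para to an aryloxy oxygen. Each change of CHO into OCHO removes an acceptor from its ring, so the second migration on a ring should be easier than the first. The formates keep the new phenols masked from the oxidant until the peroxide is destroyed by sulfite, and the methanolysis is run under argon because the polyphenoxide is sensitive to air.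

**Step 19**
Reactants: 23 decahydroxy hexaaryl pentaether hexamethyl ether
Product: 24 target hexadecahydroxy hexaaryl pentaether (CNP0114537.0)
Conditions: BBr3 (1 M in CH2Cl2, excess), CH2Cl2, −78 °C → rt; MeOH, 0 °C; H2O; gas outlet through a scrubber
Reagents that add atoms: none
Why: Lewis acid cleavage of aryl methyl ethers: boron binds the ether oxygen and bromide attacks the methyl carbon by SN2 substitution. Diaryl ethers have no alkyl carbon to attack and stay intact; the free hydroxyls are held as borates until the quench.

## Compound list

1 | 2-fluoro-4-methoxyphenol | COc1ccc(O)c(F)c1 | starting material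
2 | 2-(2-fluoro-4-methoxyphenoxy)oxane (racemic) | COc1ccc(OC2CCCCO2)c(F)c1 | intermediate
3 | 2-(5-bromo-2-fluoro-4-methoxyphenoxy)oxane (racemic) | COc1cc(F)c(OC2CCCCO2)cc1Br | intermediate
4 | lithium (dimethylamino)[4-fluoro-2-methoxy-5-(oxan-2-yloxy)phenyl]methanolate (mixture of stereoisomers, not isolated) | COc1cc(F)c(OC2CCCCO2)cc1C([O-])N(C)C.[Li+] | intermediate
5 | 4-fluoro-2-methoxy-5-(oxan-2-yloxy)benzene-1,3-dicarbaldehyde (racemic; monomer for rings C and E) | COc1c(C=O)cc(OC2CCCCO2)c(F)c1C=O | intermediate
6 | 4-fluoro-3,5-dimethylphenol | Cc1cc(O)cc(C)c1F | starting material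
7 | 4-fluoro-3,5-dimethylphenyl acetate | CC(=O)Oc1cc(C)c(F)c(C)c1 | intermediate
8 | 3,5-bis(dibromomethyl)-4-fluorophenyl acetate | CC(=O)Oc1cc(C(Br)Br)c(F)c(C(Br)Br)c1 | intermediate
9 | 2-fluoro-5-hydroxybenzene-1,3-dicarbaldehyde | O=Cc1cc(O)cc(C=O)c1F | intermediate
10 | 2-fluoro-5-(oxan-2-yloxy)benzene-1,3-dicarbaldehyde (racemic; monomer for rings B and D) | O=Cc1cc(OC2CCCCO2)cc(C=O)c1F | intermediate
11 | 2-fluoro-5-methoxybenzene-1,3-dicarbaldehyde (monomer for ring A) | COc1cc(C=O)c(F)c(C=O)c1 | intermediate
12 | 3,4,5-trimethoxyphenol | COc1cc(O)cc(OC)c1OC | starting material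
13 | 2-methoxy-5-(oxan-2-yloxy)-4-(3,4,5-trimethoxyphenoxy)benzene-1,3-dicarbaldehyde (F–E, racemic) | C1CCC(Oc2cc(C=O)c(OC)c(C=O)c2Oc2cc(OC)c(OC)c(OC)c2)OC1 | intermediate
14 | 5-hydroxy-2-methoxy-4-(3,4,5-trimethoxyphenoxy)benzene-1,3-dicarbaldehyde (F–E phenol) | Oc1cc(C=O)c(OC)c(C=O)c1Oc1cc(OC)c(OC)c(OC)c1 | intermediate
15 | 2-[3,5-diformyl-4-methoxy-2-(3,4,5-trimethoxyphenoxy)phenoxy]-5-(oxan-2-yloxy)benzene-1,3-dicarbaldehyde (F–E–D, racemic) | C1CCC(Oc2cc(C=O)c(Oc3cc(C=O)c(OC)c(C=O)c3Oc3cc(OC)c(OC)c(OC)c3)c(C=O)c2)OC1 | intermediate
16 | 2-[3,5-diformyl-4-methoxy-2-(3,4,5-trimethoxyphenoxy)phenoxy]-5-hydroxybenzene-1,3-dicarbaldehyde (F–E–D phenol) | Oc1cc(C=O)c(Oc2cc(C=O)c(OC)c(C=O)c2Oc2cc(OC)c(OC)c(OC)c2)c(C=O)c1 | intermediate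
17 | F–E–D–C hexaaldehyde, ring C O1 as oxan-2-yl ether (racemic) | C1CCC(Oc2cc(C=O)c(OC)c(C=O)c2Oc2cc(C=O)c(Oc3cc(C=O)c(OC)c(C=O)c3Oc3cc(OC)c(OC)c(OC)c3)c(C=O)c2)OC1 | intermediate
18 | F–E–D–C hexaaldehyde, free hydroxyl at C1 of ring C | Oc1cc(C=O)c(OC)c(C=O)c1Oc1cc(C=O)c(Oc2cc(C=O)c(OC)c(C=O)c2Oc2cc(OC)c(OC)c(OC)c2)c(C=O)c1 | intermediate
19 | F–E–D–C–B octaaldehyde, ring B O1 as oxan-2-yl ether (racemic) | C1CCC(Oc2cc(C=O)c(Oc3cc(C=O)c(OC)c(C=O)c3Oc3cc(C=O)c(Oc4cc(C=O)c(OC)c(C=O)c4Oc4cc(OC)c(OC)c(OC)c4)c(C=O)c3)c(C=O)c2)OC1 | intermediate
20 | F–E–D–C–B octaaldehyde, free hydroxyl at C1 of ring B | Oc1cc(C=O)c(Oc2cc(C=O)c(OC)c(C=O)c2Oc2cc(C=O)c(Oc3cc(C=O)c(OC)c(C=O)c3Oc3cc(OC)c(OC)c(OC)c3)c(C=O)c2)c(C=O)c1 | intermediate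
21 | hexaaryl pentaether decacarbaldehyde (formyl at C2, C6 of ring A and C3, C5 of rings B to E; six methyl ethers) | COc1cc(C=O)c(Oc2cc(C=O)c(Oc3cc(C=O)c(OC)c(C=O)c3Oc3cc(C=O)c(Oc4cc(C=O)c(OC)c(C=O)c4Oc4cc(OC)c(OC)c(OC)c4)c(C=O)c3)c(C=O)c2)c(C=O)c1 | intermediate
22 | hexaaryl pentaether decaformate (formyloxy at every former formyl carbon; not isolated) | COc1cc(OC=O)c(Oc2cc(OC=O)c(Oc3cc(OC=O)c(OC)c(OC=O)c3Oc3cc(OC=O)c(Oc4cc(OC=O)c(OC)c(OC=O)c4Oc4cc(OC)c(OC)c(OC)c4)c(OC=O)c3)c(OC=O)c2)c(OC=O)c1 | intermediate
23 | decahydroxy hexaaryl pentaether hexamethyl ether | COc1cc(O)c(Oc2cc(O)c(Oc3cc(O)c(OC)c(O)c3Oc3cc(O)c(Oc4cc(O)c(OC)c(O)c4Oc4cc(OC)c(OC)c(OC)c4)c(O)c3)c(O)c2)c(O)c1 | intermediate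
24 | hexadecahydroxy hexaaryl pentaether (CNP0114537.0) | Oc1cc(O)c(Oc2cc(O)c(Oc3cc(O)c(O)c(O)c3Oc3cc(O)c(Oc4cc(O)c(O)c(O)c4Oc4cc(O)c(O)c(O)c4)c(O)c3)c(O)c2)c(O)c1 | target

## Step count and least certain steps

Total step count: 19. Longest linear sequence: 14 steps (steps 1 to 3 and 9 to 19).

**Step 18 (key step).** The most likely failure is hydride migration in place of aryl migration at the formyl groups of rings A, B and D. Each of these has only one ortho aryloxy oxygen and a second carbonyl meta to it until its partner has reacted, and hydride migration would leave carboxylic acids. Incomplete conversion at one of ten sites, or early hydrolysis of formates that exposes free phenols to the oxidant, would also spoil the product. The fallback uses reactions that are each long established for aryl aldehydes and aryl methyl ketones, and in which the aryl group competes only with methyl. From 21, MeMgBr (THF, −78 °C) would add to all formyl groups to give the decakis(1-hydroxyethyl) compound F1 as a mixture of diastereomers. Dess–Martin periodinane would oxidise it to the decaacetyl compound F2. Baeyer–Villiger oxidation with CF3CO3H (from urea–hydrogen peroxide and trifluoroacetic anhydride, Na2HPO4, CH2Cl2) would give the decaacetate F3. K2CO3 in methanol under argon would then return the route to 23.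

**Step 3.** The second metalation may stay incomplete, the ortho-fluoroaryllithium may lose LiF to an aryne if the temperature rises, or dimethylamine may displace the activated fluoride during work-up. As a fallback the two carbons are introduced in separate operations. From 3, LiTMP (THF, −78 °C) and DMF would give 3-bromo-6-fluoro-2-methoxy-5-(oxan-2-yloxy)benzaldehyde F4. Suzuki–Miyaura coupling with potassium vinyltrifluoroborate (PdCl2(dppf), Et3N, propan-1-ol, 80 °C) would give 3-ethenyl-6-fluoro-2-methoxy-5-(oxan-2-yloxy)benzaldehyde F5. Lemieux–Johnson cleavage (K2OsO4·2H2O cat., NaIO4, 2,6-lutidine, dioxane/H2O) would return the route to 5.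

**Step 2.** Bromination may go ortho to the acetal oxygen (C6) and not to C5, or the acetal may be lost to traces of acid, after which the free hydroxyl directs bromine to C6. As a fallback the oxygen at C1 is deactivated as an ester so that only the methoxy group directs. From 1, Ac2O/Et3N would give 2-fluoro-4-methoxyphenyl acetate F6. NBS in MeCN would give 5-bromo-2-fluoro-4-methoxyphenyl acetate F7. K2CO3 in methanol would give 5-bromo-2-fluoro-4-methoxyphenol F8, and dihydropyran with PPTS would return the route to 3.

**Step 15 (the same concern holds for steps 11, 13 and 17).** The phenoxide may attack an existing ether carbon that lies between two formyl groups and displace an aryloxide. This exchange would scramble the chain, and it becomes more probable as the number of such carbons grows. As a fallback the coupling is run without carbonate and without a reservoir of phenoxide. From 18, hexamethyldisilazane would give the trimethylsilyl ether F9. F9 and 10 with CsF (cat.) in DMF at room temperature should couple by fluoride-triggered desilylative substitution, in which each displaced fluoride frees the next phenoxide, and the route is rejoined at 19.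

**Step 19.** The borate of the decaphenol may be poorly soluble and leave methoxy groups uncleaved, and the free hexadecaphenol may be lost to air oxidation or poor recovery from water. As a fallback the product is isolated through a stable derivative. From 23, after BBr3 and the methanol quench, the crude material would be acetylated at once (Ac2O, pyridine, DMAP cat.) to the hexadecaacetate F10, which can be purified on silica. K2CO3 (cat.) in methanol under argon, followed by acidification, would then give 24.

## Further compounds

F1 | step 18 | hexaaryl pentaether with 1-hydroxyethyl in place of each formyl group of 21 (mixture of diastereomers) | COc1cc(C(C)O)c(Oc2cc(C(C)O)c(Oc3cc(C(C)O)c(OC)c(C(C)O)c3Oc3cc(C(C)O)c(Oc4cc(C(C)O)c(OC)c(C(C)O)c4Oc4cc(OC)c(OC)c(OC)c4)c(C(C)O)c3)c(C(C)O)c2)c(C(C)O)c1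
F2 | step 18 | hexaaryl pentaether with acetyl in place of each formyl group of 21 | COc1cc(C(C)=O)c(Oc2cc(C(C)=O)c(Oc3cc(C(C)=O)c(OC)c(C(C)=O)c3Oc3cc(C(C)=O)c(Oc4cc(C(C)=O)c(OC)c(C(C)=O)c4Oc4cc(OC)c(OC)c(OC)c4)c(C(C)=O)c3)c(C(C)=O)c2)c(C(C)=O)c1
F3 | step 18 | decaacetate of 23 | COc1cc(OC(C)=O)c(Oc2cc(OC(C)=O)c(Oc3cc(OC(C)=O)c(OC)c(OC(C)=O)c3Oc3cc(OC(C)=O)c(Oc4cc(OC(C)=O)c(OC)c(OC(C)=O)c4Oc4cc(OC)c(OC)c(OC)c4)c(OC(C)=O)c3)c(OC(C)=O)c2)c(OC(C)=O)c1
F4 | step 3 | 3-bromo-6-fluoro-2-methoxy-5-(oxan-2-yloxy)benzaldehyde (racemic) | COc1c(Br)cc(OC2CCCCO2)c(F)c1C=O
F5 | step 3 | 3-ethenyl-6-fluoro-2-methoxy-5-(oxan-2-yloxy)benzaldehyde (racemic) | COc1c(C=C)cc(OC2CCCCO2)c(F)c1C=O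
F6 | step 2 | 2-fluoro-4-methoxyphenyl acetate | COc1ccc(OC(C)=O)c(F)c1
F7 | step 2 | 5-bromo-2-fluoro-4-methoxyphenyl acetate | COc1cc(F)c(OC(C)=O)cc1Br
F8 | step 2 | 5-bromo-2-fluoro-4-methoxyphenol | COc1cc(F)c(O)cc1Br
F9 | step 15 | trimethylsilyl ether of 18 | C[Si](C)(C)Oc1cc(C=O)c(OC)c(C=O)c1Oc1cc(C=O)c(Oc2cc(C=O)c(OC)c(C=O)c2Oc2cc(OC)c(OC)c(OC)c2)c(C=O)c1
F10 | step 19 | hexadecaacetate of 24 | CC(=O)Oc1cc(OC(C)=O)c(Oc2cc(OC(C)=O)c(Oc3cc(OC(C)=O)c(OC(C)=O)c(OC(C)=O)c3Oc3cc(OC(C)=O)c(Oc4cc(OC(C)=O)c(OC(C)=O)c(OC(C)=O)c4Oc4cc(OC(C)=O)c(OC(C)=O)c(OC(C)=O)c4)c(OC(C)=O)c3)c(OC(C)=O)c2)c(OC(C)=O)c1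
A1 | alternative 1 | hexaaryl pentaether with ring D C3 hydroxyl free, C5 ethoxy and fourteen methyl ethers | COc1cc(OC)c(Oc2cc(OC)c(Oc3cc(OC)c(OC)c(OC)c3Oc3cc(O)c(Oc4cc(OC)c(OC)c(OC)c4Oc4cc(OC)c(OC)c(OC)c4)c(OCC)c3)c(OC)c2)c(OC)c1
A2 | alternative 1 | 3-ethoxy-4-[3,4,5-trimethoxy-2-(3,4,5-trimethoxyphenoxy)phenoxy]cyclobut-2-en-1-one (racemic) | CCOC1=CC(=O)C1Oc1cc(OC)c(OC)c(OC)c1Oc1cc(OC)c(OC)c(OC)c1
A3 | alternative 1 | ethynyl ether at C2 of ring C of the permethylated A–B–C triaryl diether | COc1cc(OC)c(Oc2cc(OC)c(Oc3cc(OC)c(OC)c(OC)c3OC#C)c(OC)c2)c(OC)c1
A4 | alternative 2 | D–E–F triaryl diether with ring E as free triol and ring D O1 benzylated | COc1cc(OCc2ccccc2)cc(OC)c1Oc1cc(O)c(O)c(O)c1Oc1cc(OC)c(OC)c(OC)c1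
A5 | alternative 2 | pyrogallol (benzene-1,2,3-triol) | Oc1cccc(O)c1O
A6 | alternative 2 | 4-(benzyloxy)-2,6-dimethoxyphenol | COc1cc(OCc2ccccc2)cc(OC)c1O
A7 | alternative 2 | 3-hydroxycyclohexa-3,5-diene-1,2-dione | O=C1C(=O)C(O)=CC=C1
A8 | alternative 2 | 5-[4-(benzyloxy)-2,6-dimethoxyphenoxy]benzene-1,2,3-triol | COc1cc(OCc2ccccc2)cc(OC)c1Oc1cc(O)c(O)c(O)c1
A9 | alternative 3 | hexaaryl pentaether with ring A as free triol and thirteen methyl ethers | Oc1cc(O)c(Oc2cc(OC)c(Oc3cc(OC)c(OC)c(OC)c3Oc3cc(OC)c(Oc4cc(OC)c(OC)c(OC)c4Oc4cc(OC)c(OC)c(OC)c4)c(OC)c3)c(OC)c2)c(O)c1
A10 | alternative 3 | methyl 2-aryloxy-3,5-dioxohexanoate carrying the permethylated B–F pentaaryl tetraether on O2 (racemic) | COC(=O)C(Oc2cc(OC)c(Oc3cc(OC)c(OC)c(OC)c3Oc3cc(OC)c(Oc4cc(OC)c(OC)c(OC)c4Oc4cc(OC)c(OC)c(OC)c4)c(OC)c3)c(OC)c2)C(=O)CC(C)=O
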